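**Strategy.** The oxolane ring (O1, C2–C5) is opened at its two C–O bonds, and each ring methylene (C2, C5) is read as a truncated vinyl group. Each exocyclic carbinol carbon then adjoins a ring carbon (C3 or C4) carrying a vinyl arm. This is, twice over, the homoallylic alcohol that a [2,3]-Wittig shift of a benzyl allyl ether leaves behind. One operation, a ligand-controlled double shift running inward from both ends of a Z,Z-diene, forms both carbinol–C3/C4 bonds and all four stereocentres. Its precursor is achiral and symmetric: the bis(3-methoxy-4-triisopropylsilyloxybenzyl) ether of (2Z,4Z)-hexa-2,4-diene-1,6-diol. Silylation, ozonolysis–reduction, monotosylate closure and fluoride finish the synthesis.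

Key step: step 6

Abbreviation: Ar = 3-methoxy-4-(triisopropylsilyloxy)phenyl.

Assumption: the bis(oxazoline) enantiomer is taken to be the one that gives the (S)-carbinols; the sense of induction is to be calibrated in a model run, and both hands of the ligand are equally available.

Step 1
Reactants: 1 vanillin; 2 chlorotriisopropylsilane
Product: 3 3-methoxy-4-(triisopropylsilyloxy)benzaldehyde
Conditions: TIPSCl (1.2 equiv), imidazole (2.5 equiv), DMF, rt
Reagents that add atoms: chlorotriisopropylsilane (2), CC(C)[Si](Cl)(C(C)C)C(C)C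
Why: Imidazole-promoted O-silylation of the only hydroxyl group, with the bulky TIPS ether chosen because it carries no acidic hydrogen and must survive t-BuLi in step 6.

Step 2
Reactants: 3 3-methoxy-4-(triisopropylsilyloxy)benzaldehyde
Product: 4 [3-methoxy-4-(triisopropylsilyloxy)phenyl]methanol
Conditions: NaBH4, MeOH, 0 °C
Reagents that add atoms: none
Why: Borohydride reduction of an aryl aldehyde, to which the aryl silyl ether is inert at 0 °C.

Step 3
Reactants: 4 [3-methoxy-4-(triisopropylsilyloxy)phenyl]methanol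
Product: 5 3-methoxy-4-(triisopropylsilyloxy)benzyl 2,2,2-trichloroacetimidate
Conditions: Cl3CCN (1.5 equiv), DBU (10 mol %), CH2Cl2, 0 °C; filtration through Et3N-treated silica
Reagents that add atoms: trichloroacetonitrile, ClC(Cl)(Cl)C#N
Why: Base-catalysed addition of the alcohol to trichloroacetonitrile (imidate formation as for PMB-type reagents) activates the benzylic carbon without passing through a labile p-silyloxybenzyl halide.

Step 4
Reactants: 6 hexa-2,4-diyne-1,6-diol
Product: 7 (2Z,4Z)-hexa-2,4-diene-1,6-diol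
Conditions: Zn dust activated with Cu(OAc)2 and AgNO3, MeOH–H2O (1:1), 25–40 °C, dark, Ar
Reagents that add atoms: none
Why: Boland-type semireduction, in which activated zinc delivers two hydrogens cis to each triple bond of a conjugated diyne and stops at the diene, fixing both Z geometries.

Step 5
Reactants: 7 (2Z,4Z)-hexa-2,4-diene-1,6-diol; 5 3-methoxy-4-(triisopropylsilyloxy)benzyl 2,2,2-trichloroacetimidate
Product: 8 (2Z,4Z)-1,6-bis{[3-methoxy-4-(triisopropylsilyloxy)phenyl]methoxy}hexa-2,4-diene
Conditions: 5 (2.4 equiv), PPTS (10 mol %), CH2Cl2–THF, 0 °C → rt, dark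
Reagents that add atoms: none
Why: Acid-catalysed trichloroacetimidate benzylation transfers the electron-rich benzyl group to both hydroxyls under nearly neutral conditions, avoiding the alkoxide bases that attack aryl silyl ethers and leaving the Z,Z-diene untouched.

Step 6
Reactants: 8 (2Z,4Z)-1,6-bis{[3-methoxy-4-(triisopropylsilyloxy)phenyl]methoxy}hexa-2,4-diene
Product: 10 (1S,2S,3S,4S)-1,4-bis[3-methoxy-4-(triisopropylsilyloxy)phenyl]-2,3-divinylbutane-1,4-diol, via mono-rearranged lithium alkoxide 9 (not isolated)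
Conditions: t-BuLi (4.5 equiv) premixed with C2-symmetric 2,2-bis(4-tert-butyl-4,5-dihydrooxazol-2-yl)propane (5 equiv, the enantiomer that furnishes 10), hexane–Et2O, −78 °C, slow addition of 8; then H2O, −78 °C → rt
Reagents that add atoms: none
Why: Proposed new method: the ligated base removes one benzylic hydrogen next to each ether oxygen, and each α-oxybenzyllithium bonds through a five-membered envelope transition state to the far carbon of its own allyl unit (diene C3, then C4, which become C2 and C3 of 10) while the O–CH2 bond breaks and the alkene moves outward to become a vinyl group, so that 8 passes through alkoxide 9, which still holds an intact Z-allyl benzyl ether, to 10; two C–C bonds form and no ring is closed. The closest known reaction type is the enantioselective [2,3]-Wittig rearrangement of isolated Z-allyl benzyl ethers, oxygenated aryl groups included, with t-BuLi and a chiral bis(oxazoline), whereas two shifts in relay across a conjugated diene are without precedent. The carbinol centres C1 and C4 are controlled by the bis(oxazoline)-bound lithium, which decides which configuration of the labile benzylic carbanion rearranges, and C2 and C3 are controlled by the Z geometry, which with the aryl group exo on the envelope links each of them syn to its carbinol. Site selectivity for the benzylic over the dienylic and aryl C–H bonds is needed and is secured by precoordination of the base to the ether oxygen in a hydrocarbon-rich medium, by A(1,3) strain in the Z,Z-diene, which resists flattening to an oxypentadienyl anion, and by the TIPS groups, which bear no acidic hydrogen and screen the arene; the vinylogous [2,5] path is an eight-electron process and is not allowed suprafacially. Diastereoselectivity in the second shift is the open point, because A(1,3)-based sterics at the new allylic centre of 9 point to the meso isomer, so reagent control has to prevail, helped by the internal lithium alkoxide, which can bridge to the lithium of the second carbanion in a six-membered array on the face that leads to the C2-symmetric product. Any half set in the wrong sense ends in the separable meso diastereomer, which should raise the enantiopurity of 10 (Horeau-type amplification).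

Step 7
Reactants: 10 (1S,2S,3S,4S)-1,4-bis[3-methoxy-4-(triisopropylsilyloxy)phenyl]-2,3-divinylbutane-1,4-diol
Product: 11 (1S,2S,3S,4S)-1,4-bis(tert-butyldimethylsilyloxy)-1,4-bis[3-methoxy-4-(triisopropylsilyloxy)phenyl]-2,3-divinylbutane
Conditions: TBSOTf (2.6 equiv), 2,6-lutidine (4 equiv), CH2Cl2, −78 → 0 °C
Reagents that add atoms: tert-butyldimethylsilyl triflate, CC(C)(C)[Si](C)(C)OS(=O)(=O)C(F)(F)F
Why: Silyl triflate/lutidine silylation of hindered secondary alcohols masks both carbinols, so that later only the primary hydroxyls can close the ring, and it touches no stereocentre.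

Step 8
Reactants: 11 (1S,2S,3S,4S)-1,4-bis(tert-butyldimethylsilyloxy)-1,4-bis[3-methoxy-4-(triisopropylsilyloxy)phenyl]-2,3-divinylbutane
Product: 13 (2R,3R)-2,3-bis{(S)-(tert-butyldimethylsilyloxy)[3-methoxy-4-(triisopropylsilyloxy)phenyl]methyl}butane-1,4-diol, via dialdehyde 12 (not isolated)
Conditions: O3, CH2Cl2–MeOH, Sudan Red 7B (indicator), −78 °C; N2 purge; then NaBH4 (excess), −78 °C → rt
Reagents that add atoms: ozone, [O-][O+]=O
Why: Ozonolysis with borohydride work-up, in which the terminal alkenes react much faster than the arenes (end point shown by the dye) and immediate cold reduction spares the α-centres of the dialdehyde from epimerisation and β-elimination.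

Step 9
Reactants: 13 (2R,3R)-2,3-bis{(S)-(tert-butyldimethylsilyloxy)[3-methoxy-4-(triisopropylsilyloxy)phenyl]methyl}butane-1,4-diol
Product: 15 (3R,4R)-3,4-bis{(S)-(tert-butyldimethylsilyloxy)[3-methoxy-4-(triisopropylsilyloxy)phenyl]methyl}oxolane, via monotosylate 14 (not isolated)
Conditions: TsCl (1.1 equiv), DMAP (cat.), pyridine, 0 → 45 °C
Reagents that add atoms: none
Why: Williamson-type 5-exo-tet closure of a 1,4-diol monotosylate, accelerated by the two vicinal branches, forms the C–O bond at a primary carbon, so all four stereocentres are untouched and the trans-3,4 relationship follows from the (2R,3R)-diol.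

Step 10
Reactants: 15 (3R,4R)-3,4-bis{(S)-(tert-butyldimethylsilyloxy)[3-methoxy-4-(triisopropylsilyloxy)phenyl]methyl}oxolane
Product: 16 (3R,4R)-3,4-bis[(S)-hydroxy(4-hydroxy-3-methoxyphenyl)methyl]oxolane (target)
Conditions: Bu4NF (6 equiv), AcOH (6 equiv), THF, 0 °C → rt
Reagents that add atoms: none
Why: Fluoride-mediated global desilylation of two aryl and two benzylic silyl ethers, with the acetic acid buffer keeping the freed phenols protonated so that no p-quinone methide forms by loss of the benzylic oxygen and the carbinol centres are kept.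

**Compound list**

1 | vanillin | COc1cc(C=O)ccc1O | starting material
2 | chlorotriisopropylsilane | CC(C)[Si](Cl)(C(C)C)C(C)C | starting material
3 | 3-methoxy-4-(triisopropylsilyloxy)benzaldehyde | COc1cc(C=O)ccc1O[Si](C(C)C)(C(C)C)C(C)C | intermediate
4 | [3-methoxy-4-(triisopropylsilyloxy)phenyl]methanol | COc1cc(CO)ccc1O[Si](C(C)C)(C(C)C)C(C)C | intermediate
5 | 3-methoxy-4-(triisopropylsilyloxy)benzyl 2,2,2-trichloroacetimidate | COc1cc(COC(=N)C(Cl)(Cl)Cl)ccc1O[Si](C(C)C)(C(C)C)C(C)C | intermediate
6 | hexa-2,4-diyne-1,6-diol | OCC#CC#CCO | starting material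
7 | (2Z,4Z)-hexa-2,4-diene-1,6-diol | OC/C=C\C=C/CO | intermediate
8 | (2Z,4Z)-1,6-bis{[3-methoxy-4-(triisopropylsilyloxy)phenyl]methoxy}hexa-2,4-diene | COc1cc(COC/C=C\C=C/COCc2ccc(O[Si](C(C)C)(C(C)C)C(C)C)c(OC)c2)ccc1O[Si](C(C)C)(C(C)C)C(C)C | intermediate
9 | lithium (1S,2S,3Z)-2-ethenyl-1-Ar-5-(Ar-methoxy)pent-3-en-1-olate (product of the first shift, not isolated) | COc1cc([C@@H]([O-])[C@@H](C=C)/C=C\COCc2ccc(O[Si](C(C)C)(C(C)C)C(C)C)c(OC)c2)ccc1O[Si](C(C)C)(C(C)C)C(C)C.[Li+] | intermediate
10 | (1S,2S,3S,4S)-1,4-bis[3-methoxy-4-(triisopropylsilyloxy)phenyl]-2,3-divinylbutane-1,4-diol | COc1cc([C@@H](O)[C@@H](C=C)[C@H](C=C)[C@H](O)c2ccc(O[Si](C(C)C)(C(C)C)C(C)C)c(OC)c2)ccc1O[Si](C(C)C)(C(C)C)C(C)C | intermediate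
11 | bis(tert-butyldimethylsilyl) ether of 10, (1S,2S,3S,4S) | COc1cc([C@@H](O[Si](C)(C)C(C)(C)C)[C@@H](C=C)[C@H](C=C)[C@H](O[Si](C)(C)C(C)(C)C)c2ccc(O[Si](C(C)C)(C(C)C)C(C)C)c(OC)c2)ccc1O[Si](C(C)C)(C(C)C)C(C)C | intermediate
12 | (2S,3S)-2,3-bis[(S)-(tert-butyldimethylsilyloxy)(Ar)methyl]butanedial (not isolated) | COc1cc([C@@H](O[Si](C)(C)C(C)(C)C)[C@@H](C=O)[C@H](C=O)[C@H](O[Si](C)(C)C(C)(C)C)c2ccc(O[Si](C(C)C)(C(C)C)C(C)C)c(OC)c2)ccc1O[Si](C(C)C)(C(C)C)C(C)C | intermediate
13 | (2R,3R)-2,3-bis[(S)-(tert-butyldimethylsilyloxy)(Ar)methyl]butane-1,4-diol | COc1cc([C@@H](O[Si](C)(C)C(C)(C)C)[C@@H](CO)[C@H](CO)[C@H](O[Si](C)(C)C(C)(C)C)c2ccc(O[Si](C(C)C)(C(C)C)C(C)C)c(OC)c2)ccc1O[Si](C(C)C)(C(C)C)C(C)C | intermediate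
14 | mono-p-toluenesulfonate of 13, (2R,3R) (not isolated) | COc1cc([C@@H](O[Si](C)(C)C(C)(C)C)[C@@H](COS(=O)(=O)c3ccc(C)cc3)[C@H](CO)[C@H](O[Si](C)(C)C(C)(C)C)c2ccc(O[Si](C(C)C)(C(C)C)C(C)C)c(OC)c2)ccc1O[Si](C(C)C)(C(C)C)C(C)C | intermediate
15 | (3R,4R)-3,4-bis[(S)-(tert-butyldimethylsilyloxy)(Ar)methyl]oxolane | COc1cc([C@@H](O[Si](C)(C)C(C)(C)C)[C@H]2COC[C@@H]2[C@H](O[Si](C)(C)C(C)(C)C)c2ccc(O[Si](C(C)C)(C(C)C)C(C)C)c(OC)c2)ccc1O[Si](C(C)C)(C(C)C)C(C)C | intermediate
16 | (3R,4R)-3,4-bis[(S)-hydroxy(4-hydroxy-3-methoxyphenyl)methyl]oxolane | COc1cc([C@@H](O)[C@H]2COC[C@@H]2[C@H](O)c2ccc(O)c(OC)c2)ccc1O | target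

**Step count.** Total steps: 10. Longest linear sequence: 9 (steps 1, 2, 3, 5, 6, 7, 8, 9, 10).

**Steps most likely to fail**

1. **Step 6.**
   - **What may go wrong:** A dienylic rather than a benzylic hydrogen may be removed, followed by 1,6-loss of benzyl oxide. The base may add to the diene. The second shift may follow the steric bias of the first-formed centres and drift into the meso series.
   - **Fallback (known chemistry):** It sets out from aldehyde 3, which is used twice, and returns at diol 13. The four centres are built one half at a time on the carbons of the future oxolane.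
     - (S)-4-Benzyloxazolidin-2-one is acylated (n-BuLi, pent-4-enoyl chloride) to the pentenoyl imide F1.
     - An Evans syn-aldol reaction (Bu2BOTf, Et3N, then 3) gives the syn-aldol imide F2, in which the auxiliary sets the first carbinol and its neighbour.
     - TBSOTf/2,6-lutidine gives the silylated imide F3, and LiBH4 removes the auxiliary to give the pentenol F4.
     - Lemieux–Johnson cleavage (OsO4 cat., NaIO4) of the allyl terminus gives the lactol F5, which PhI(OAc)2/TEMPO oxidises to the β-substituted butyrolactone F6.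
     - LDA, then 3, gives the trans-aldol lactone F7. The enolate is attacked anti to the β-branch, and both carbinol epimers form.
     - Dess–Martin periodinane converges both epimers on the keto lactone F8.
     - Zn(BH4)2 reduces the chelated β-keto lactone to the syn-hydroxy lactone F9.
     - TBSOTf gives the bis-silylated lactone F10, and LiAlH4 opens it to 13.

2. **Step 8.**
   - **What may go wrong:** Ozone may over-oxidise the electron-rich arenes, or epimerisation and β-elimination may occur at the aldehyde stage.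
   - **Fallback:** It sets out from 11 and returns at 13. OsO4 (cat.)/NMO, which ignores the arenes, dihydroxylates both vinyl groups to the bis(1,2-diol) F11. This is a mixture at the two new carbinols, which are destroyed in the next operation. NaIO4 in buffered aqueous THF cleaves it to dialdehyde 12, and NaBH4 added directly gives 13.

3. **Step 5.**
   - **What may go wrong:** Acid may ionise the dienylic C–O bonds with loss of Z geometry, the imidate may rearrange to the amide, or the reaction may stall at the mono-ether.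
   - **Fallback:** It sets out from 6 (with 5) and returns at 8, reversing the order of events. The robust diyne diol 6 is benzylated with 5 (PPTS or camphorsulfonic acid, CH2Cl2–THF) to the diyne bis(benzyl) ether F12. The Z,Z geometry is then installed by twofold syn-hydroboration with dicyclohexylborane, followed by protonolysis of both alkenylboranes with AcOH, a known route from conjugated diynes to cis,cis-dienes. This gives 8.

**Further compounds**

F1 | step 6 | (4S)-4-benzyl-3-(pent-4-enoyl)-1,3-oxazolidin-2-one | C=CCCC(=O)N1[C@@H](Cc2ccccc2)COC1=O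
F2 | step 6 | (4S)-4-benzyl-3-[(2S)-2-{(S)-hydroxy(Ar)methyl}pent-4-enoyl]-1,3-oxazolidin-2-one | COc1cc([C@@H](O)[C@H](CC=C)C(=O)N2[C@@H](Cc3ccccc3)COC2=O)ccc1O[Si](C(C)C)(C(C)C)C(C)C
F3 | step 6 | tert-butyldimethylsilyl ether of F2 | COc1cc([C@@H](O[Si](C)(C)C(C)(C)C)[C@H](CC=C)C(=O)N2[C@@H](Cc3ccccc3)COC2=O)ccc1O[Si](C(C)C)(C(C)C)C(C)C
F4 | step 6 | (2R)-2-[(S)-(tert-butyldimethylsilyloxy)(Ar)methyl]pent-4-en-1-ol | COc1cc([C@@H](O[Si](C)(C)C(C)(C)C)[C@H](CC=C)CO)ccc1O[Si](C(C)C)(C(C)C)C(C)C
F5 | step 6 | (4R)-4-[(S)-(tert-butyldimethylsilyloxy)(Ar)methyl]oxolan-2-ol (anomers) | COc1cc([C@@H](O[Si](C)(C)C(C)(C)C)[C@H]2COC(O)C2)ccc1O[Si](C(C)C)(C(C)C)C(C)C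
F6 | step 6 | (4R)-4-[(S)-(tert-butyldimethylsilyloxy)(Ar)methyl]oxolan-2-one | COc1cc([C@@H](O[Si](C)(C)C(C)(C)C)[C@H]2COC(=O)C2)ccc1O[Si](C(C)C)(C(C)C)C(C)C
F7 | step 6 | (3S,4R)-3-[hydroxy(Ar)methyl]-4-[(S)-(tert-butyldimethylsilyloxy)(Ar)methyl]oxolan-2-one (carbinol epimers) | COc1cc([C@@H](O[Si](C)(C)C(C)(C)C)[C@H]2COC(=O)[C@@H]2C(O)c2ccc(O[Si](C(C)C)(C(C)C)C(C)C)c(OC)c2)ccc1O[Si](C(C)C)(C(C)C)C(C)C
F8 | step 6 | (3S,4R)-3-(Ar-carbonyl)-4-[(S)-(tert-butyldimethylsilyloxy)(Ar)methyl]oxolan-2-one | COc1cc([C@@H](O[Si](C)(C)C(C)(C)C)[C@H]2COC(=O)[C@@H]2C(=O)c2ccc(O[Si](C(C)C)(C(C)C)C(C)C)c(OC)c2)ccc1O[Si](C(C)C)(C(C)C)C(C)C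
F9 | step 6 | (3S,4R)-3-[(S)-hydroxy(Ar)methyl]-4-[(S)-(tert-butyldimethylsilyloxy)(Ar)methyl]oxolan-2-one | COc1cc([C@@H](O[Si](C)(C)C(C)(C)C)[C@H]2COC(=O)[C@@H]2[C@H](O)c2ccc(O[Si](C(C)C)(C(C)C)C(C)C)c(OC)c2)ccc1O[Si](C(C)C)(C(C)C)C(C)C
F10 | step 6 | (3S,4R)-3,4-bis[(S)-(tert-butyldimethylsilyloxy)(Ar)methyl]oxolan-2-one | COc1cc([C@@H](O[Si](C)(C)C(C)(C)C)[C@H]2COC(=O)[C@@H]2[C@H](O[Si](C)(C)C(C)(C)C)c2ccc(O[Si](C(C)C)(C(C)C)C(C)C)c(OC)c2)ccc1O[Si](C(C)C)(C(C)C)C(C)C
F11 | step 8 | bis(1,2-diol) from dihydroxylation of both vinyl groups of 11 (new carbinols undefined) | COc1cc([C@@H](O[Si](C)(C)C(C)(C)C)[C@@H](C(O)CO)[C@H](C(O)CO)[C@H](O[Si](C)(C)C(C)(C)C)c2ccc(O[Si](C(C)C)(C(C)C)C(C)C)c(OC)c2)ccc1O[Si](C(C)C)(C(C)C)C(C)C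
F12 | step 5 | 1,6-bis{[3-methoxy-4-(triisopropylsilyloxy)phenyl]methoxy}hexa-2,4-diyne | COc1cc(COCC#CC#CCOCc2ccc(O[Si](C(C)C)(C(C)C)C(C)C)c(OC)c2)ccc1O[Si](C(C)C)(C(C)C)C(C)C
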